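The route rests on cutting the Cα–Cβ bond (C11–C7) of the α-methylene-γ-butyrolactone (ring B), which is trans-fused to the ten-membered carbocycle (ring A). C7 lies between two oxygen-bearing carbons, C6 and C8. This O–C–O triad is read as a C6 propiolate next to a trans-7,8-oxirane. One titanocene-catalysed reductive epoxide opening gives the C7 radical and closes ring B 5-exo-dig onto C11. The same operation creates the exocyclic C11=C13 methylene at the lactone oxidation level, sets C7, and frees only C8–OH for the epoxyangelate. The precursor 14 is an acyclic epoxy ester from (S)-malate. Ring A is closed later by metathesis at C4=C5.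

Key step: step 12

Remark: locants C1–C15 are the germacrane locants of the target and are used for all intermediates (ring A = C1–C10; ring B = O, C6, C7, C11, C12; C13 exocyclic methylene, C14 ester carbon, C15 methyl).

Assumption: of the two antipodes of the menthol-derived titanocene, the one matched to C7–O cleavage in 14 is used; it is found by one test run with each.

Step 1
Reactants: 1 methyl angelate
Product: 2 (2Z)-2-methylbut-2-en-1-ol
Conditions: LiAlH4, Et2O, 0 °C; then H2O
Reagents that add atoms: none
Why: Hydride reduction of the ester to the primary allylic alcohol, which leaves the Z-alkene untouched at 0 °C.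

Step 2
Reactants: 2 (2Z)-2-methylbut-2-en-1-ol
Product: 3 [(2S,3R)-2,3-dimethyloxiran-2-yl]methanol
Conditions: Ti(OiPr)4 (10 mol %), L-(+)-diisopropyl tartrate (12 mol %), t-BuOOH, 4 Å MS, CH2Cl2, −20 °C
Reagents that add atoms: tert-butyl hydroperoxide CC(C)(C)OO
Why: Sharpless asymmetric epoxidation of a primary allylic alcohol, in which the L-(+)-tartrate chooses the alkene face that gives (2S,3R) and the Z geometry is copied into the cis relation of CH2OH and the C3 methyl group.

Step 3
Reactants: 3 [(2S,3R)-2,3-dimethyloxiran-2-yl]methanol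
Product: 4 (2R,3R)-2,3-dimethyloxirane-2-carboxylic acid (epoxyangelic acid)
Conditions: TEMPO (10 mol %), PhI(OAc)2, MeCN/H2O, rt
Reagents that add atoms: water O
Why: TEMPO/PhI(OAc)2 oxidation of the primary alcohol through the aldehyde hydrate to the acid under nearly neutral conditions, which should leave the oxirane and both stereocentres alone.

Step 4
Reactants: 5 dimethyl (S)-malate
Product: 6 methyl (3S)-3,4-dihydroxybutanoate
Conditions: BH3·SMe2, NaBH4 (5 mol %), THF, 0 °C to rt; then MeOH
Reagents that add atoms: none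
Why: Hydroxyl-directed borane reduction, in which the borane bound to the free OH reduces only the neighbouring ester through a five-membered chelate, so that C9 comes unchanged from the chiral pool.

Step 5
Reactants: 6 methyl (3S)-3,4-dihydroxybutanoate
Product: 7 methyl (3S)-3,4-bis(triethylsilyloxy)butanoate
Conditions: Et3SiCl, imidazole, CH2Cl2, 0 °C to rt
Reagents that add atoms: chlorotriethylsilane CC[Si](Cl)(CC)CC
Why: Standard silyl ether formation on both hydroxyl groups; the triethylsilyl group is chosen because it allows step 7 and a very mild last step.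

Step 6
Reactants: 7 methyl (3S)-3,4-bis(triethylsilyloxy)butanoate
Product: 9 methyl (2E)-2-[(1S)-1,2-bis(triethylsilyloxy)ethyl]-4,4-dimethoxybut-2-enoate, via β-acetoxy ester 8 (not isolated)
Conditions: LiN(iPr)2, THF, −78 °C; (MeO)2CHCHO (dried); Ac2O, −78 to 0 °C; DBU, 0 °C to rt
Reagents that add atoms: 2,2-dimethoxyacetaldehyde COC(OC)C=O; acetic anhydride CC(=O)OC(C)=O (its acetyl group stays only in 8)
Why: Aldol condensation (aldol addition of the lithium ester enolate at C10, O-acetylation, E1cB elimination), in which acetate leaves far more easily than the C9 silyloxy group and the reversible carbanion stage should favour the E-alkene with C2 trans to the ester, as in the target.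

Step 7
Reactants: 9 methyl (2E)-2-[(1S)-1,2-bis(triethylsilyloxy)ethyl]-4,4-dimethoxybut-2-enoate
Product: 10 methyl (2E)-4,4-dimethoxy-2-[(1S)-2-oxo-1-(triethylsilyloxy)ethyl]but-2-enoate
Conditions: (COCl)2, DMSO, CH2Cl2, −78 to −30 °C; Et3N
Reagents that add atoms: none
Why: Swern oxidation that acts directly on the unhindered primary triethylsilyl ether and gives the C8 aldehyde, while the secondary C9 ether and the acetal stay.

Step 8
Reactants: 10 methyl (2E)-4,4-dimethoxy-2-[(1S)-2-oxo-1-(triethylsilyloxy)ethyl]but-2-enoate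
Product: 11 methyl (2E,3R,4E)-2-(2,2-dimethoxyethylidene)-6-oxo-3-(triethylsilyloxy)hex-4-enoate
Conditions: Ph3P=CHCHO, CH2Cl2, rt
Reagents that add atoms: (triphenylphosphoranylidene)acetaldehyde O=CC=P(c1ccccc1)(c1ccccc1)c1ccccc1
Why: Wittig reaction with a stabilised ylide, which is neutral enough for the C9 centre and should give the E-configured C7=C8 enal.

Step 9
Reactants: 11 methyl (2E,3R,4E)-2-(2,2-dimethoxyethylidene)-6-oxo-3-(triethylsilyloxy)hex-4-enoate
Product: 12 methyl (2E,3R,4E,6RS)-2-(2,2-dimethoxyethylidene)-6-hydroxy-3-(triethylsilyloxy)octa-4,7-dienoate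
Conditions: CH2=CHMgBr, THF, −78 °C; aq. NH4Cl
Reagents that add atoms: vinylmagnesium bromide C=C[Mg]Br
Why: Grignard 1,2-addition to the enal, which is much faster than attack on the hindered enoate; it has no facial control, so both C6 epimers form and are sorted in step 10.

Step 10
Reactants: 12 methyl (2E,3R,4E,6RS)-2-(2,2-dimethoxyethylidene)-6-hydroxy-3-(triethylsilyloxy)octa-4,7-dienoate
Product: 13 methyl (2E,3S)-2-(2,2-dimethoxyethylidene)-3-{(2S,3R)-3-[(1R)-1-hydroxyprop-2-enyl]oxiran-2-yl}-3-(triethylsilyloxy)propanoate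
Conditions: Ti(OiPr)4 (10 mol %), D-(−)-diisopropyl tartrate (15 mol %), t-BuOOH (0.5 equiv), 4 Å MS, CH2Cl2, −20 °C
Reagents that add atoms: tert-butyl hydroperoxide CC(C)(C)OO
Why: Sharpless asymmetric epoxidation run as a kinetic resolution, in which the D-(−)-tartrate catalyst epoxidises only the (6R)-epimer fast, at the more nucleophilic disubstituted C7=C8 alkene, to the erythro epoxy alcohol (6R,7R,8S), so that C6 is selected and C8 is set while the (6S)-epimer stays behind and is separated.

Step 11
Reactants: 13 methyl (2E,3S)-2-(2,2-dimethoxyethylidene)-3-{(2S,3R)-3-[(1R)-1-hydroxyprop-2-enyl]oxiran-2-yl}-3-(triethylsilyloxy)propanoate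
Product: 14 C6 propiolate of 13 (6R,7R,8S,9S)
Conditions: HC≡CCO2H, DCC, DMAP (10 mol %), CH2Cl2, −20 to 0 °C
Reagents that add atoms: propiolic acid C#CC(=O)O
Why: Steglich esterification of the only free hydroxyl group with retention at C6; the low temperature and little DMAP limit addition to the alkynoate.

Step 12
Reactants: 14 C6 propiolate of 13 (6R,7R,8S,9S)
Product: 15 methyl (2E,3S,4S)-2-(2,2-dimethoxyethylidene)-4-hydroxy-4-[(2R,3R)-4-methylidene-5-oxo-2-vinyloxolan-3-yl]-3-(triethylsilyloxy)butanoate
Conditions: bis(neomenthylcyclopentadienyl)titanium dichloride (C10H19C5H4)2TiCl2 (20 mol %), Mn, 2,4,6-collidine·HCl, THF (5 mM), 50 °C, slow addition of 14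
Reagents that add atoms: none
Why: Proposed new method: trivalent titanium, formed in the flask from the titanocene dichloride and Mn, binds the oxirane oxygen of 14 and cleaves the C7–O bond by single-electron transfer, the C7 radical (C8 keeps its oxygen and its configuration as a tetravalent titanium alkoxide) adds to the inner alkyne carbon C11 of the C6 propiolate, and the σ-vinyl radical at C13 is reduced by a second trivalent titanium and protonated by collidinium chloride, which also releases C8–OH and the catalyst. The closest known reaction types are the titanocene-mediated epoxide opening/5-exo-dig cyclisation of epoxy propargyl ethers to 3-methylenetetrahydrofurans and the tin hydride cyclisation of 2-bromoalkyl propiolates to α-methylene-γ-butyrolactones; new is the ester tether in the titanium manifold, which delivers the lactone oxidation level at once. Ring B is the only ring closed, in the 5-exo-dig mode through the C7–C11 bond. C7 is the only new stereocentre and is set by the C6 stereocentre, since in the envelope-like transition state the C6 vinyl group and the C8 chain avoid each other and end up trans on ring B. The step needs C7–O and not C8–O cleavage, which the matched menthol-derived titanocene controls (catalyst-controlled regiodivergent opening of trans-epoxides made from allylic alcohols) and which the substrate backs, because only the C7 radical has a five-membered path to the alkyne, and it needs exo attack, which the linear alkyne enforces. It also needs ring closure to outrun further reduction of the radical, for which low titanium concentration, slow addition, high dilution and 50 °C (faster access to the s-cis ester rotamer) are chosen.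

Step 13
Reactants: 15 methyl (2E,3S,4S)-2-(2,2-dimethoxyethylidene)-4-hydroxy-4-[(2R,3R)-4-methylidene-5-oxo-2-vinyloxolan-3-yl]-3-(triethylsilyloxy)butanoate; 4 (2R,3R)-2,3-dimethyloxirane-2-carboxylic acid
Product: 16 methyl (2E,3S,4S)-2-(2,2-dimethoxyethylidene)-4-{[(2R,3R)-2,3-dimethyloxirane-2-carbonyl]oxy}-4-[(2R,3S)-4-methylidene-5-oxo-2-vinyloxolan-3-yl]-3-(triethylsilyloxy)butanoate
Conditions: DCC, DMAP, CH2Cl2, rt
Reagents that add atoms: none
Why: Steglich esterification of C8–OH, the only free hydroxyl group because the key step released it alone, with retention at C8 and at both centres of the acid.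

Step 14
Reactants: 16 methyl (2E,3S,4S)-2-(2,2-dimethoxyethylidene)-4-{[(2R,3R)-2,3-dimethyloxirane-2-carbonyl]oxy}-4-[(2R,3S)-4-methylidene-5-oxo-2-vinyloxolan-3-yl]-3-(triethylsilyloxy)butanoate
Product: 18 methyl (2E,3S,4S)-4-{[(2R,3R)-2,3-dimethyloxirane-2-carbonyl]oxy}-4-[(2R,3S)-4-methylidene-5-oxo-2-vinyloxolan-3-yl]-2-(2-oxoethylidene)-3-(triethylsilyloxy)butanoate, via collidinium salt 17 (not isolated)
Conditions: Et3SiOTf, 2,4,6-collidine, CH2Cl2, 0 °C; then H2O
Reagents that add atoms: water O; 2,4,6-collidine Cc1cc(C)nc(C)c1 and triethylsilyl triflate CC[Si](CC)(CC)OS(=O)(=O)C(F)(F)F (both only in 17)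
Why: Acetal cleavage through an N-(α-methoxyalkyl)pyridinium salt that is hydrolysed on addition of water, a weakly basic method that should spare the C9 silyl ether, whose loss would let C9–OH and the C2 aldehyde collapse to a furan.

Step 15
Reactants: 18 methyl (2E,3S,4S)-4-{[(2R,3R)-2,3-dimethyloxirane-2-carbonyl]oxy}-4-[(2R,3S)-4-methylidene-5-oxo-2-vinyloxolan-3-yl]-2-(2-oxoethylidene)-3-(triethylsilyloxy)butanoate
Product: 20 methyl (2E,3S,4S)-4-{[(2R,3R)-2,3-dimethyloxirane-2-carbonyl]oxy}-4-[(2R,3S)-4-methylidene-5-oxo-2-vinyloxolan-3-yl]-2-{[(2R,3S)-3-(prop-1-en-2-yl)oxiran-2-yl]methylidene}-3-(triethylsilyloxy)butanoate, via syn-chlorohydrin 19 (not isolated)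
Conditions: CH2=C(CH3)CH2Cl, LiN(c-C6H11)2, (−)-Ipc2BOMe, Et2O, −95 °C; BF3·OEt2; 18, −95 °C; 8-hydroxyquinoline; then DBU, CH2Cl2, 0 °C to rt
Reagents that add atoms: 3-chloro-2-methylprop-1-ene C=C(C)CCl
Why: Asymmetric γ-chloroallylboration followed by Williamson-type oxirane closure, in which the Z-chloroallylborane reacts through a chair transition state to the syn chlorohydrin, the isopinocampheyl groups from (+)-α-pinene choose the aldehyde face (2R), and the SN2 closure inverts C3 to give the cis-(2R,3S)-oxirane with its isopropenyl group.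

Step 16
Reactants: 20 methyl (2E,3S,4S)-4-{[(2R,3R)-2,3-dimethyloxirane-2-carbonyl]oxy}-4-[(2R,3S)-4-methylidene-5-oxo-2-vinyloxolan-3-yl]-2-{[(2R,3S)-3-(prop-1-en-2-yl)oxiran-2-yl]methylidene}-3-(triethylsilyloxy)butanoate
Product: 21 9-O-triethylsilyl ether of 22
Conditions: second-generation Hoveyda–Grubbs catalyst RuCl2(H2IMes)(=CH-C6H4-2-OiPr) (15 mol %), CH2Cl2 (0.5 mM), 40 °C
Reagents that add atoms: none
Why: Ring-closing metathesis in which ruthenium loads on the monosubstituted C6 vinyl group and closes onto the isopropenyl group, the cis-oxirane and the ring-cis C1=C10 alkene fold the chain into a U shape, the ten-membered ring should take up the new trisubstituted C4=C5 alkene as the Z isomer, and the electron-poor C11=C13 and C1=C10 alkenes are spectators.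

Step 17
Reactants: 21 9-O-triethylsilyl ether of 22
Product: 22 target CNP0291485.1
Conditions: HF·pyridine, pyridine, THF, 0 °C
Reagents that add atoms: none
Why: Fluoride-driven cleavage of the labile triethylsilyl ether in a pyridine-buffered medium, mild enough for the divinyl oxirane, the glycidic ester and the α-methylene lactone, and not basic enough for acyl shift from O8 to O9.

Compound list

1 | methyl angelate, methyl (2Z)-2-methylbut-2-enoate | C/C=C(/C)C(=O)OC | starting material
2 | (2Z)-2-methylbut-2-en-1-ol | C/C=C(/C)CO | intermediate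
3 | [(2S,3R)-2,3-dimethyloxiran-2-yl]methanol | OC[C@]1(C)O[C@@H]1C | intermediate
4 | (2R,3R)-2,3-dimethyloxirane-2-carboxylic acid | OC(=O)[C@]1(C)O[C@@H]1C | intermediate
5 | dimethyl (S)-malate | COC(=O)C[C@H](O)C(=O)OC | starting material
6 | methyl (3S)-3,4-dihydroxybutanoate | COC(=O)C[C@H](O)CO | intermediate
7 | methyl (3S)-3,4-bis(triethylsilyloxy)butanoate | COC(=O)C[C@H](O[Si](CC)(CC)CC)CO[Si](CC)(CC)CC | intermediate
8 | methyl 3-acetoxy-2-[(1S)-1,2-bis(triethylsilyloxy)ethyl]-4,4-dimethoxybutanoate (epimers at C10 and C1) | COC(=O)C(C(OC(C)=O)C(OC)OC)[C@H](O[Si](CC)(CC)CC)CO[Si](CC)(CC)CC | intermediate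
9 | methyl (2E)-2-[(1S)-1,2-bis(triethylsilyloxy)ethyl]-4,4-dimethoxybut-2-enoate | COC(=O)/C(=C/C(OC)OC)[C@H](O[Si](CC)(CC)CC)CO[Si](CC)(CC)CC | intermediate
10 | methyl (2E)-4,4-dimethoxy-2-[(1S)-2-oxo-1-(triethylsilyloxy)ethyl]but-2-enoate | COC(=O)/C(=C/C(OC)OC)[C@H](O[Si](CC)(CC)CC)C=O | intermediate
11 | methyl (2E,3R,4E)-2-(2,2-dimethoxyethylidene)-6-oxo-3-(triethylsilyloxy)hex-4-enoate | COC(=O)/C(=C/C(OC)OC)[C@H](O[Si](CC)(CC)CC)/C=C/C=O | intermediate
12 | methyl (2E,3R,4E,6RS)-2-(2,2-dimethoxyethylidene)-6-hydroxy-3-(triethylsilyloxy)octa-4,7-dienoate | COC(=O)/C(=C/C(OC)OC)[C@H](O[Si](CC)(CC)CC)/C=C/C(O)C=C | intermediate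
13 | erythro epoxy alcohol (6R,7R,8S,9S) | COC(=O)/C(=C/C(OC)OC)[C@H](O[Si](CC)(CC)CC)[C@H]1O[C@@H]1[C@H](O)C=C | intermediate
14 | C6 propiolate of 13 | COC(=O)/C(=C/C(OC)OC)[C@H](O[Si](CC)(CC)CC)[C@H]1O[C@@H]1[C@H](OC(=O)C#C)C=C | intermediate
15 | trans α-methylene-γ-butyrolactone with free C8–OH (6R,7R,8S,9S) | COC(=O)/C(=C/C(OC)OC)[C@H](O[Si](CC)(CC)CC)[C@@H](O)[C@H]1C(=C)C(=O)O[C@@H]1C=C | intermediate
16 | C8 (2R,3R)-epoxyangelate of 15 | COC(=O)/C(=C/C(OC)OC)[C@H](O[Si](CC)(CC)CC)[C@@H](OC(=O)[C@]2(C)O[C@@H]2C)[C@H]1C(=C)C(=O)O[C@@H]1C=C | intermediate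
17 | N-(α-methoxyalkyl)-2,4,6-collidinium triflate from 16 (C2 epimers) | COC(=O)/C(=C/C(OC)[n+]1c(C)cc(C)cc1C)[C@H](O[Si](CC)(CC)CC)[C@@H](OC(=O)[C@]2(C)O[C@@H]2C)[C@H]3C(=C)C(=O)O[C@@H]3C=C.[O-]S(=O)(=O)C(F)(F)F | intermediate
18 | C2 aldehyde | COC(=O)/C(=C/C=O)[C@H](O[Si](CC)(CC)CC)[C@@H](OC(=O)[C@]2(C)O[C@@H]2C)[C@H]1C(=C)C(=O)O[C@@H]1C=C | intermediate
19 | (2R,3R)-syn-chlorohydrin | COC(=O)/C(=C/[C@@H](O)[C@H](Cl)C(C)=C)[C@H](O[Si](CC)(CC)CC)[C@@H](OC(=O)[C@]2(C)O[C@@H]2C)[C@H]3C(=C)C(=O)O[C@@H]3C=C | intermediate
20 | cis-(2R,3S)-isopropenyl oxirane, open-chain diene | COC(=O)/C(=C/[C@H]1O[C@H]1C(C)=C)[C@H](O[Si](CC)(CC)CC)[C@@H](OC(=O)[C@]2(C)O[C@@H]2C)[C@H]3C(=C)C(=O)O[C@@H]3C=C | intermediate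
21 | 9-O-triethylsilyl ether of the target | C=C1C(=O)O[C@@H]2/C=C(/C)[C@@H]3O[C@@H]3/C=C(/C(=O)OC)[C@H](O[Si](CC)(CC)CC)[C@@H](OC(=O)[C@]3(C)O[C@@H]3C)[C@@H]12 | intermediate
22 | CNP0291485.1, methyl 2α,3α-epoxy-8β-[(2R,3R)-epoxyangeloyloxy]-9α-hydroxy-12,6α-olido-germacra-1(10)E,4Z,11(13)-trien-14-oate | C=C1C(=O)O[C@@H]2/C=C(/C)[C@@H]3O[C@@H]3/C=C(/C(=O)OC)[C@H](O)[C@@H](OC(=O)[C@]3(C)O[C@@H]3C)[C@@H]12 | target

Total step count: 17. Longest linear sequence: 14 (steps 4 to 17); steps 1 to 3 run in parallel.

Steps most likely to fail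

Step 12.
- The ester prefers the s-trans rotamer, which keeps C11 away from the C7 radical.
- Several processes may then outrun ring closure:
  - further reduction of the radical with loss of a β-oxygen group (deoxygenation);
  - a 1,2-shift of the C6 vinyl group;
  - hydrogen transfer from C9–H to the vinyl radical;
  - cleavage of the C8–O bond.
- The fallback sets out from 13 and moves the same C7–C11 closure to the known, much faster ether-tethered manifold.
- O-propargylation (propargyl bromide, Ag2O, CH2Cl2) should give the propargyl ether F1.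
- The known titanocene-mediated opening/5-exo-dig cyclisation (Cp2TiCl2, Mn, 2,4,6-collidine·HCl, THF, rt) should give the 3-methylenetetrahydrofuran F2.
- Steglich esterification with 4 should give its C8 epoxyangelate F3.
- Allylic oxidation of the ring O–CH2 group (CrO3·3,5-dimethylpyrazole, CH2Cl2, −20 °C) comes back to the route at 16.

Step 16.
- Possible failures:
  - oligomerisation through the C6 vinyl group;
  - capture of ruthenium by the α-methylene group;
  - poor control of the C4=C5 geometry;
  - Cope rearrangement of the cis-divinyl oxirane on warming.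
- The fallback sets out from 19, isolated this time, and changes the order of ring closure and oxirane formation.
- Metathesis of the flexible chlorohydrin (same ruthenium catalyst, CH2Cl2, 40 °C) should give the macrocyclic chlorohydrin F4, which holds no divinyl oxirane.
- DBU in CH2Cl2 then closes the cis-oxirane inside ring A and comes back at 21.

Step 15.
- Possible failures:
  - incomplete formation of the lithiated methallyl chloride or of its borane;
  - loss of the Z geometry of the reagent;
  - damage by BF3;
  - poor facial selectivity.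
- The fallback sets out from 18 and comes back at 19.
- A Barbier reaction with In powder and 3-bromo-1-chloro-2-methylprop-1-ene in DMF at 0 °C is a neutral γ-chloroallylation that touches only the aldehyde.
- Without reagent control, 19 has to be separated from its diastereomers before the DBU closure to 20.
- No compound outside the list is made (F0).

Further compounds
F1 | step 12 | C6 propargyl ether of 13 | COC(=O)/C(=C/C(OC)OC)[C@H](O[Si](CC)(CC)CC)[C@H]1O[C@@H]1[C@H](OCC#C)C=C
F2 | step 12 | 3-methylenetetrahydrofuran analogue of 15 (CH2 in place of the C12 carbonyl) | COC(=O)/C(=C/C(OC)OC)[C@H](O[Si](CC)(CC)CC)[C@@H](O)[C@H]1C(=C)CO[C@@H]1C=C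
F3 | step 12 | C8 (2R,3R)-epoxyangelate of F2 | COC(=O)/C(=C/C(OC)OC)[C@H](O[Si](CC)(CC)CC)[C@@H](OC(=O)[C@]2(C)O[C@@H]2C)[C@H]1C(=C)CO[C@@H]1C=C
F4 | step 16 | ten-membered (2R,3R)-chlorohydrin, ring A closed and oxirane still open | C=C1C(=O)O[C@@H]2/C=C(/C)[C@@H](Cl)[C@H](O)/C=C(/C(=O)OC)[C@H](O[Si](CC)(CC)CC)[C@@H](OC(=O)[C@]3(C)O[C@@H]3C)[C@@H]12
F0 | step 15 | none | none
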